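**Plan**

- Numbering: in each of rings A–F (lettered from the 2,4,6-trihydroxyphenyl end), C1 is the carbon whose oxygen faces the ring A side (in ring A, the oxygen para to the ether). The hydroxyls at C3 and C5 then lie ortho or para to the ether carbon that faces ring G (C4 in rings A, B, D, F; C6 in rings C, E).
- Feature used: those twelve C3/C5 hydroxyls are carried as formyl groups. Each formyl group first activates a C4–F or C6–F bond for SNAr and is converted into OH at the end.
- Retrosynthetic cuts, in order: five O–benzyl bonds (ring A C1–O, ring C C4–O, ring G C3/C4/C5–O); twelve aryl C–O bonds at C3/C5 of rings A–F (back to C–CHO); six diaryl ether C–O bonds at C4/C6 (phenoxide plus C–F).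
- Forward: the chain is joined linearly G → F → E → D → C → B → A by six SNAr couplings. Each coupling except the last is followed by removal of an allyl group from the new terminal phenol. No ring is formed at any stage.
- Stereochemistry: none; the target has no stereocentre.

Key step: step 25

Assumption: 4-fluoro-3-hydroxybenzaldehyde and 3-fluoro-4-hydroxybenzaldehyde are taken as catalogue compounds alongside 4-fluorophenol and 3,4,5-tris(benzyloxy)benzaldehyde.

**Ring G phenol**

Step 1
Reactants: 1 3,4,5-tris(benzyloxy)benzaldehyde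
Product: 3 3,4,5-tris(benzyloxy)phenol, via aryl formate 2 (not isolated)
Conditions: mCPBA, CH2Cl2, rt; then Et3N (cat.), MeOH, rt
Reagents that add atoms: mCPBA, OOC(=O)c1cccc(Cl)c1
Why: Dakin-type Baeyer–Villiger oxidation, in which the ring carbon para to a benzyloxy donor migrates in the Criegee adduct and the resulting formate is cleaved by methanolysis.

**Fluoro-dialdehyde for rings A, B, D and F**

Step 2
Reactants: 4 4-fluorophenol
Product: 5 (4-fluorophenoxy)triisopropylsilane
Conditions: TIPSCl, imidazole, DMF, rt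
Reagents that add atoms: TIPSCl, CC(C)[Si](Cl)(C(C)C)C(C)C
Why: Imidazole-promoted silylation of a phenol; the bulky silyl group is chosen because it keeps the oxygen from directing lithiation in the next step.

Step 3
Reactants: 5 (4-fluorophenoxy)triisopropylsilane
Product: 8 2-fluoro-5-(triisopropylsilyloxy)isophthalaldehyde, via lithium hemiaminal alkoxide 6 (not isolated), via dilithium bis(hemiaminal alkoxide) 7 (not isolated)
Conditions: s-BuLi, THF, –78 °C; DMF; s-BuLi, –78 °C; DMF; then aq. HCl, 0 °C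
Reagents that add atoms: DMF, CN(C)C=O
Why: Fluorine-directed ortho-metalation with formylation, run twice in one flask: the shielded oxygen cannot direct, so s-BuLi deprotonates next to fluorine, and the first DMF adduct persists as a lithium hemiaminal alkoxide (in situ aldehyde protection) while the second position next to fluorine is lithiated and formylated.

Step 4
Reactants: 8 2-fluoro-5-(triisopropylsilyloxy)isophthalaldehyde
Product: 9 5-(allyloxy)-2-fluoroisophthalaldehyde
Conditions: allyl bromide (excess), CsF, DMF, 0 °C to rt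
Reagents that add atoms: allyl bromide, C=CCBr
Why: Fluoride-triggered desilylation with in situ Williamson alkylation; the excess of allyl bromide should trap the phenoxide before it can attack an activated C–F bond.

Step 5
Reactants: 8 2-fluoro-5-(triisopropylsilyloxy)isophthalaldehyde
Product: 10 5-(benzyloxy)-2-fluoroisophthalaldehyde
Conditions: BnBr (excess), CsF, DMF, 0 °C to rt
Reagents that add atoms: benzyl bromide, BrCc1ccccc1
Why: The same fluoride-triggered desilylation and Williamson alkylation, here installing the permanent benzyl ether of ring A.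

**Fluoro-dialdehyde for ring E**

Step 6
Reactants: 11 4-fluoro-3-hydroxybenzaldehyde
Product: 12 4-fluoro-3-(triisopropylsilyloxy)benzaldehyde
Conditions: TIPSCl, imidazole, DMF, rt
Reagents that add atoms: TIPSCl, CC(C)[Si](Cl)(C(C)C)C(C)C
Why: Imidazole-promoted silylation of the phenol, again to shield the oxygen during lithiation.

Step 7
Reactants: 12 4-fluoro-3-(triisopropylsilyloxy)benzaldehyde
Product: 15 4-fluoro-5-(triisopropylsilyloxy)isophthalaldehyde, via lithium piperazinyl alkoxide 13 (not isolated), via dilithium bis(hemiaminal alkoxide) 14 (not isolated)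
Conditions: 1-methylpiperazine, n-BuLi, THF, –78 °C, then 12; s-BuLi, –78 °C; DMF; then aq. HCl, 0 °C
Reagents that add atoms: DMF, CN(C)C=O
Why: Comins-type in situ protection of the aldehyde as a weakly directing α-amino alkoxide, then fluorine-directed ortho-lithiation and formylation at C5, the only free position next to fluorine.

Step 8
Reactants: 15 4-fluoro-5-(triisopropylsilyloxy)isophthalaldehyde
Product: 16 5-(allyloxy)-4-fluoroisophthalaldehyde
Conditions: allyl bromide (excess), CsF, DMF, 0 °C to rt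
Reagents that add atoms: allyl bromide, C=CCBr
Why: Fluoride-triggered desilylation with in situ Williamson alkylation, as in step 4.

**Fluoro-dialdehyde for ring C**

Step 9
Reactants: 17 3-fluoro-4-hydroxybenzaldehyde
Product: 18 4-(allyloxy)-3-fluorobenzaldehyde
Conditions: allyl bromide, K2CO3, DMF, rt
Reagents that add atoms: allyl bromide, C=CCBr
Why: Williamson ether synthesis; the fluorine is meta to the formyl group and so is not displaced.

Step 10
Reactants: 18 4-(allyloxy)-3-fluorobenzaldehyde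
Product: 20 4-(allyloxy)-3-fluorophenol, via aryl formate 19 (not isolated)
Conditions: 30% H2O2, H2SO4 (cat.), MeOH, rt
Reagents that add atoms: hydrogen peroxide, OO
Why: Acid-catalysed Dakin oxidation, in which the para allyloxy donor drives aryl migration; hydrogen peroxide should not epoxidise the allyl group, as a peracid might.

Step 11
Reactants: 20 4-(allyloxy)-3-fluorophenol
Product: 21 4-(allyloxy)-3-fluoro-2,6-bis(hydroxymethyl)phenol
Conditions: 37% aq. CH2O (excess), NaOH, H2O, 25–40 °C
Reagents that add atoms: formaldehyde, C=O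
Why: Lederer–Manasse hydroxymethylation; the phenoxide adds to formaldehyde at both ortho positions because the para position is blocked, and the basic medium leaves the allyl ether intact (a Duff formylation in hot acid would not).

Step 12
Reactants: 21 4-(allyloxy)-3-fluoro-2,6-bis(hydroxymethyl)phenol
Product: 22 [5-(allyloxy)-2-(benzyloxy)-4-fluoro-1,3-phenylene]dimethanol
Conditions: BnBr, K2CO3, acetone, 50 °C
Reagents that add atoms: benzyl bromide, BrCc1ccccc1
Why: Williamson ether synthesis; carbonate deprotonates only the phenol, and the C–F bond is still unactivated at this oxidation level.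

Step 13
Reactants: 22 [5-(allyloxy)-2-(benzyloxy)-4-fluoro-1,3-phenylene]dimethanol
Product: 23 5-(allyloxy)-2-(benzyloxy)-4-fluoroisophthalaldehyde
Conditions: activated MnO2, CH2Cl2, rt
Reagents that add atoms: none
Why: MnO2 oxidation of benzylic alcohols stops at the aldehyde and spares allyl and benzyl ethers; it switches on the C–F bond by placing formyl groups ortho and para to it.

**Chain assembly, G to A**

Step 14
Reactants: 3 3,4,5-tris(benzyloxy)phenol; 9 5-(allyloxy)-2-fluoroisophthalaldehyde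
Product: 24 5-(allyloxy)-2-[3,4,5-tris(benzyloxy)phenoxy]isophthalaldehyde (dimer G–F)
Conditions: K2CO3, DMF, rt
Reagents that add atoms: none
Why: SNAr by addition–elimination; the C–F carbon is flanked by two ortho formyl groups that stabilise the Meisenheimer adduct, and fluoride is the best leaving group for this mechanism.

Step 15
Reactants: 24 dimer G–F allyl ether
Product: 25 5-hydroxy-2-[3,4,5-tris(benzyloxy)phenoxy]isophthalaldehyde (dimer G–F phenol)
Conditions: Pd(PPh3)4 (cat.), p-TolSO2H, CH2Cl2, rt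
Reagents that add atoms: none
Why: Tsuji–Trost deallylation; zerovalent palladium ionises the aryl allyl ether and the sulfinate captures the π-allyl unit, a scavenger that cannot condense with aldehydes and leaves benzyl ethers untouched.

Step 16
Reactants: 25 dimer G–F phenol; 16 5-(allyloxy)-4-fluoroisophthalaldehyde
Product: 26 trimer G–F–E allyl ether, 5-(allyloxy)-4-{3,5-diformyl-4-[3,4,5-tris(benzyloxy)phenoxy]phenoxy}isophthalaldehyde
Conditions: K2CO3, DMF, rt to 40 °C
Reagents that add atoms: none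
Why: SNAr at a C–F carbon with formyl groups ortho and para; the phenoxide of 25 has its formyl groups meta and so stays nucleophilic, while its own ether carbon is deactivated by the para phenoxide.

Step 17
Reactants: 26 trimer G–F–E allyl ether
Product: 27 trimer G–F–E phenol, 5-hydroxy-4-{3,5-diformyl-4-[3,4,5-tris(benzyloxy)phenoxy]phenoxy}isophthalaldehyde
Conditions: Pd(PPh3)4 (cat.), p-TolSO2H, CH2Cl2, rt
Reagents that add atoms: none
Why: Tsuji–Trost deallylation with sulfinate capture; the freed phenoxide cannot undergo Smiles rearrangement because the neighbouring ring F carbon carries its formyl groups meta.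

Step 18
Reactants: 27 trimer G–F–E phenol; 9 5-(allyloxy)-2-fluoroisophthalaldehyde
Product: 28 tetramer G–F–E–D allyl ether (hexa-aldehyde; ring D is a 5-(allyloxy)isophthalaldehyde unit bound at its C2 to the former phenol oxygen of 27)
Conditions: K2CO3, DMF, rt
Reagents that add atoms: none
Why: SNAr at the doubly ortho-formyl-activated C–F carbon, which is reactive enough at room temperature that the existing activated diaryl ethers should not exchange.

Step 19
Reactants: 28 tetramer G–F–E–D allyl ether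
Product: 29 tetramer G–F–E–D phenol (hexa-aldehyde, free OH on ring D)
Conditions: Pd(PPh3)4 (cat.), p-TolSO2H, CH2Cl2, rt
Reagents that add atoms: none
Why: Tsuji–Trost deallylation with sulfinate capture, as in step 15.

Step 20
Reactants: 29 tetramer G–F–E–D phenol; 23 5-(allyloxy)-2-(benzyloxy)-4-fluoroisophthalaldehyde
Product: 30 pentamer G–F–E–D–C allyl ether (octa-aldehyde; ring C is a 5-(allyloxy)-2-(benzyloxy)isophthalaldehyde unit bound at its C4 to the former phenol oxygen of 29)
Conditions: K2CO3, DMF, 40 °C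
Reagents that add atoms: none
Why: SNAr at a C–F carbon with formyl groups ortho and para; the unhindered ring D phenoxide attacks, and gentle warming offsets the donor effect of the ortho allyloxy group.

Step 21
Reactants: 30 pentamer allyl ether
Product: 31 pentamer G–F–E–D–C phenol (octa-aldehyde, free OH on ring C)
Conditions: Pd(PPh3)4 (cat.), p-TolSO2H, CH2Cl2, rt
Reagents that add atoms: none
Why: Tsuji–Trost deallylation with sulfinate capture; the ring C benzyl ether is inert.

Step 22
Reactants: 31 pentamer phenol; 9 5-(allyloxy)-2-fluoroisophthalaldehyde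
Product: 32 hexamer G–F–E–D–C–B allyl ether (deca-aldehyde; ring B is a 5-(allyloxy)isophthalaldehyde unit bound at its C2 to the former phenol oxygen of 31)
Conditions: K2CO3, DMF, rt
Reagents that add atoms: none
Why: SNAr at the doubly ortho-formyl-activated C–F carbon, as in step 18.

Step 23
Reactants: 32 hexamer allyl ether
Product: 33 hexamer G–F–E–D–C–B phenol (deca-aldehyde, free OH on ring B)
Conditions: Pd(PPh3)4 (cat.), p-TolSO2H, CH2Cl2, rt
Reagents that add atoms: none
Why: Tsuji–Trost deallylation with sulfinate capture, as in step 15.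

Step 24
Reactants: 33 hexamer phenol; 10 5-(benzyloxy)-2-fluoroisophthalaldehyde
Product: 34 dodeca-formyl heptamer with five benzyl ethers (ring A is a 5-(benzyloxy)isophthalaldehyde unit bound at its C2 to the former phenol oxygen of 33)
Conditions: K2CO3, DMF, rt
Reagents that add atoms: none
Why: SNAr at the doubly ortho-formyl-activated C–F carbon; it closes the chain with a benzyl-capped ring A, so no alkene remains for the oxidation.

**Unveiling**

Step 25
Reactants: 34 dodeca-formyl heptamer
Product: 36 dodecaphenol heptamer with five benzyl ethers, via dodecaformate 35 (not isolated)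
Conditions: mCPBA (excess), CH2Cl2, rt to 35 °C; Me2S; then HCl (cat.), degassed MeOH, rt, Ar
Reagents that add atoms: mCPBA, OOC(=O)c1cccc(Cl)c1
Why: Each formyl group adds peracid to give a Criegee adduct, from which the ring carbon migrates to the peroxide oxygen with loss of 3-chlorobenzoate, so that twelve aryl formates (35) and twelve new aryl C–O bonds result; the closest known reaction is the Dakin-type Baeyer–Villiger oxidation of ortho- or para-aryloxybenzaldehydes made by SNAr, here asked to run twelve times on one substrate. No ring closes and no stereocentre is created. The selectivity needed is aryl over hydride migration at every site; the substrate favours it because each formyl-bearing carbon (C3 and C5 of rings A–F) has the ether oxygen of C4 or C6 ortho or para to it, ring C having the benzyloxy oxygen at C4 as a second donor, and the unbuffered, mildly acidic medium favours the aryl shift. Benzyl and diaryl ethers are inert to the peracid, and the phenols stay masked as formates until the excess oxidant has been destroyed with Me2S. Acidic methanolysis under argon then frees the twelve phenols without exposing the electron-rich polyphenol to base, air or peracid.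

Step 26
Reactants: 36 dodecaphenol heptamer with five benzyl ethers
Product: 37 CNP0351377.0
Conditions: H2 (1 atm), 10% Pd/C, THF/MeOH, rt
Reagents that add atoms: none
Why: Catalytic hydrogenolysis cleaves the five benzyl ethers, while diaryl ethers and free phenols are stable to it.

**Compound list**

1 | 3,4,5-tris(benzyloxy)benzaldehyde | O=Cc1cc(OCc2ccccc2)c(OCc2ccccc2)c(OCc2ccccc2)c1 | starting material
2 | 3,4,5-tris(benzyloxy)phenyl formate | O=COc1cc(OCc2ccccc2)c(OCc2ccccc2)c(OCc2ccccc2)c1 | intermediate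
3 | 3,4,5-tris(benzyloxy)phenol | Oc1cc(OCc2ccccc2)c(OCc2ccccc2)c(OCc2ccccc2)c1 | intermediate
4 | 4-fluorophenol | Oc1ccc(F)cc1 | starting material
5 | (4-fluorophenoxy)triisopropylsilane | CC(C)[Si](Oc1ccc(F)cc1)(C(C)C)C(C)C | intermediate
6 | lithium (dimethylamino)[2-fluoro-5-(triisopropylsilyloxy)phenyl]methanolate (racemic) | [Li]OC(N(C)C)c1cc(O[Si](C(C)C)(C(C)C)C(C)C)ccc1F | intermediate
7 | dilithium bis(hemiaminal alkoxide) of 8 (stereoisomer mixture) | [Li]OC(N(C)C)c1cc(O[Si](C(C)C)(C(C)C)C(C)C)cc(C(O[Li])N(C)C)c1F | intermediate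
8 | 2-fluoro-5-(triisopropylsilyloxy)isophthalaldehyde | O=Cc1cc(O[Si](C(C)C)(C(C)C)C(C)C)cc(C=O)c1F | intermediate
9 | 5-(allyloxy)-2-fluoroisophthalaldehyde | C=CCOc1cc(C=O)c(F)c(C=O)c1 | intermediate
10 | 5-(benzyloxy)-2-fluoroisophthalaldehyde | O=Cc1cc(OCc2ccccc2)cc(C=O)c1F | intermediate
11 | 4-fluoro-3-hydroxybenzaldehyde | O=Cc1ccc(F)c(O)c1 | starting material
12 | 4-fluoro-3-(triisopropylsilyloxy)benzaldehyde | O=Cc1ccc(F)c(O[Si](C(C)C)(C(C)C)C(C)C)c1 | intermediate
13 | lithium [4-fluoro-3-(triisopropylsilyloxy)phenyl](4-methylpiperazin-1-yl)methanolate (racemic) | [Li]OC(N1CCN(C)CC1)c1ccc(F)c(O[Si](C(C)C)(C(C)C)C(C)C)c1 | intermediate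
14 | dilithium bis(hemiaminal alkoxide) of 15 (stereoisomer mixture) | [Li]OC(N(C)C)c1cc(C(O[Li])N2CCN(C)CC2)cc(O[Si](C(C)C)(C(C)C)C(C)C)c1F | intermediate
15 | 4-fluoro-5-(triisopropylsilyloxy)isophthalaldehyde | O=Cc1cc(C=O)c(F)c(O[Si](C(C)C)(C(C)C)C(C)C)c1 | intermediate
16 | 5-(allyloxy)-4-fluoroisophthalaldehyde | C=CCOc1cc(C=O)cc(C=O)c1F | intermediate
17 | 3-fluoro-4-hydroxybenzaldehyde | O=Cc1ccc(O)c(F)c1 | starting material
18 | 4-(allyloxy)-3-fluorobenzaldehyde | O=Cc1ccc(OCC=C)c(F)c1 | intermediate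
19 | 4-(allyloxy)-3-fluorophenyl formate | O=COc1ccc(OCC=C)c(F)c1 | intermediate
20 | 4-(allyloxy)-3-fluorophenol | Oc1ccc(OCC=C)c(F)c1 | intermediate
21 | 4-(allyloxy)-3-fluoro-2,6-bis(hydroxymethyl)phenol | OCc1cc(OCC=C)c(F)c(CO)c1O | intermediate
22 | [5-(allyloxy)-2-(benzyloxy)-4-fluoro-1,3-phenylene]dimethanol | OCc1cc(OCC=C)c(F)c(CO)c1OCc1ccccc1 | intermediate
23 | 5-(allyloxy)-2-(benzyloxy)-4-fluoroisophthalaldehyde | O=Cc1cc(OCC=C)c(F)c(C=O)c1OCc1ccccc1 | intermediate
24 | dimer G–F allyl ether | C=CCOc6cc(C=O)c(Oc7cc(OCc8ccccc8)c(OCc8ccccc8)c(OCc8ccccc8)c7)c(C=O)c6 | intermediate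
25 | dimer G–F phenol | Oc6cc(C=O)c(Oc7cc(OCc8ccccc8)c(OCc8ccccc8)c(OCc8ccccc8)c7)c(C=O)c6 | intermediate
26 | trimer G–F–E allyl ether | C=CCOc5cc(C=O)cc(C=O)c5Oc6cc(C=O)c(Oc7cc(OCc8ccccc8)c(OCc8ccccc8)c(OCc8ccccc8)c7)c(C=O)c6 | intermediate
27 | trimer G–F–E phenol | Oc5cc(C=O)cc(C=O)c5Oc6cc(C=O)c(Oc7cc(OCc8ccccc8)c(OCc8ccccc8)c(OCc8ccccc8)c7)c(C=O)c6 | intermediate
28 | tetramer G–F–E–D allyl ether | C=CCOc4cc(C=O)c(Oc5cc(C=O)cc(C=O)c5Oc6cc(C=O)c(Oc7cc(OCc8ccccc8)c(OCc8ccccc8)c(OCc8ccccc8)c7)c(C=O)c6)c(C=O)c4 | intermediate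
29 | tetramer G–F–E–D phenol | Oc4cc(C=O)c(Oc5cc(C=O)cc(C=O)c5Oc6cc(C=O)c(Oc7cc(OCc8ccccc8)c(OCc8ccccc8)c(OCc8ccccc8)c7)c(C=O)c6)c(C=O)c4 | intermediate
30 | pentamer G–F–E–D–C allyl ether | C=CCOc3cc(C=O)c(OCc8ccccc8)c(C=O)c3Oc4cc(C=O)c(Oc5cc(C=O)cc(C=O)c5Oc6cc(C=O)c(Oc7cc(OCc8ccccc8)c(OCc8ccccc8)c(OCc8ccccc8)c7)c(C=O)c6)c(C=O)c4 | intermediate
31 | pentamer G–F–E–D–C phenol | Oc3cc(C=O)c(OCc8ccccc8)c(C=O)c3Oc4cc(C=O)c(Oc5cc(C=O)cc(C=O)c5Oc6cc(C=O)c(Oc7cc(OCc8ccccc8)c(OCc8ccccc8)c(OCc8ccccc8)c7)c(C=O)c6)c(C=O)c4 | intermediate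
32 | hexamer G–F–E–D–C–B allyl ether | C=CCOc2cc(C=O)c(Oc3cc(C=O)c(OCc8ccccc8)c(C=O)c3Oc4cc(C=O)c(Oc5cc(C=O)cc(C=O)c5Oc6cc(C=O)c(Oc7cc(OCc8ccccc8)c(OCc8ccccc8)c(OCc8ccccc8)c7)c(C=O)c6)c(C=O)c4)c(C=O)c2 | intermediate
33 | hexamer G–F–E–D–C–B phenol | Oc2cc(C=O)c(Oc3cc(C=O)c(OCc8ccccc8)c(C=O)c3Oc4cc(C=O)c(Oc5cc(C=O)cc(C=O)c5Oc6cc(C=O)c(Oc7cc(OCc8ccccc8)c(OCc8ccccc8)c(OCc8ccccc8)c7)c(C=O)c6)c(C=O)c4)c(C=O)c2 | intermediate
34 | dodeca-formyl heptamer, five benzyl ethers | c8ccccc8COc1cc(C=O)c(Oc2cc(C=O)c(Oc3cc(C=O)c(OCc8ccccc8)c(C=O)c3Oc4cc(C=O)c(Oc5cc(C=O)cc(C=O)c5Oc6cc(C=O)c(Oc7cc(OCc8ccccc8)c(OCc8ccccc8)c(OCc8ccccc8)c7)c(C=O)c6)c(C=O)c4)c(C=O)c2)c(C=O)c1 | intermediate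
35 | dodecaformate heptamer, five benzyl ethers | c8ccccc8COc1cc(OC=O)c(Oc2cc(OC=O)c(Oc3cc(OC=O)c(OCc8ccccc8)c(OC=O)c3Oc4cc(OC=O)c(Oc5cc(OC=O)cc(OC=O)c5Oc6cc(OC=O)c(Oc7cc(OCc8ccccc8)c(OCc8ccccc8)c(OCc8ccccc8)c7)c(OC=O)c6)c(OC=O)c4)c(OC=O)c2)c(OC=O)c1 | intermediate
36 | dodecaphenol heptamer, five benzyl ethers | c8ccccc8COc1cc(O)c(Oc2cc(O)c(Oc3cc(O)c(OCc8ccccc8)c(O)c3Oc4cc(O)c(Oc5cc(O)cc(O)c5Oc6cc(O)c(Oc7cc(OCc8ccccc8)c(OCc8ccccc8)c(OCc8ccccc8)c7)c(O)c6)c(O)c4)c(O)c2)c(O)c1 | intermediate
37 | CNP0351377.0 | Oc1cc(O)c(Oc2cc(O)c(Oc3cc(O)c(O)c(O)c3Oc4cc(O)c(Oc5cc(O)cc(O)c5Oc6cc(O)c(Oc7cc(O)c(O)c(O)c7)c(O)c6)c(O)c4)c(O)c2)c(O)c1 | target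

**Step count**

Total: 26 steps. Longest linear sequence: 16 steps (4 → 5 → 8 → 9 → 24 → … → 37; steps 2, 3, 4 and 14–26).

**Steps most likely to fail**

Step 25. Hydride rather than aryl migration may occur at the less electron-rich formyl groups (those with a single aryloxy donor and a meta formyl neighbour), giving carboxylic acids. The oxidation may also stall at mixed aldehyde/formate stages, or the peracid may attack the electron-rich ring G. Fallback: setting out from 34, twelvefold addition of MeMgBr (THF, –78 to 0 °C) should give the dodeca(1-hydroxyethyl) heptamer F1. Oxidation with Dess–Martin periodinane should give the dodeca-acetyl heptamer F2. Its Baeyer–Villiger oxidation with mCPBA under CF3CO2H catalysis has no hydride pathway, and aryl migrates in preference to methyl, so it should give the dodeca-acetate heptamer F3. Methanolysis (HCl, degassed MeOH) returns to the route at 36.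

Step 3. The second deprotonation may be misdirected to the position next to the hemiaminal alkoxide, or the alkoxide may collapse in the flask so that s-BuLi adds to the freed aldehyde. Fallback: setting out from 5, a single lithiation and formylation (s-BuLi, THF, –78 °C; DMF) should give 2-fluoro-5-(triisopropylsilyloxy)benzaldehyde F4. Acetalisation with ethylene glycol (pyridinium tosylate, toluene, Dean–Stark) should give 2-[2-fluoro-5-(triisopropylsilyloxy)phenyl]-1,3-dioxolane F5. A second fluorine-directed lithiation and formylation should give 3-(1,3-dioxolan-2-yl)-2-fluoro-5-(triisopropylsilyloxy)benzaldehyde F6. Mild aqueous acid (HCl, THF, rt) removes the acetal and returns to the route at 8.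

Step 4 (and its twins, steps 5 and 8). The transient phenoxide may attack the activated C–F bond of starting material or product before it is alkylated, which would give diaryl ether oligomers. Fallback: setting out from 8, desilylation under acidic, non-basic conditions (HF·pyridine, THF, 0 °C) should give neutral 2-fluoro-5-hydroxyisophthalaldehyde F7. Mitsunobu etherification with allyl alcohol (PPh3, diisopropyl azodicarboxylate, THF, 0 °C), which never builds up free phenoxide, returns to the route at 9.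

**Further compounds**

F1 | step 25 | dodeca(1-hydroxyethyl) heptamer, five benzyl ethers (diastereomer mixture) | c8ccccc8COc1cc(C(C)O)c(Oc2cc(C(C)O)c(Oc3cc(C(C)O)c(OCc8ccccc8)c(C(C)O)c3Oc4cc(C(C)O)c(Oc5cc(C(C)O)cc(C(C)O)c5Oc6cc(C(C)O)c(Oc7cc(OCc8ccccc8)c(OCc8ccccc8)c(OCc8ccccc8)c7)c(C(C)O)c6)c(C(C)O)c4)c(C(C)O)c2)c(C(C)O)c1
F2 | step 25 | dodeca-acetyl heptamer, five benzyl ethers | c8ccccc8COc1cc(C(C)=O)c(Oc2cc(C(C)=O)c(Oc3cc(C(C)=O)c(OCc8ccccc8)c(C(C)=O)c3Oc4cc(C(C)=O)c(Oc5cc(C(C)=O)cc(C(C)=O)c5Oc6cc(C(C)=O)c(Oc7cc(OCc8ccccc8)c(OCc8ccccc8)c(OCc8ccccc8)c7)c(C(C)=O)c6)c(C(C)=O)c4)c(C(C)=O)c2)c(C(C)=O)c1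
F3 | step 25 | dodeca-acetate heptamer, five benzyl ethers | c8ccccc8COc1cc(OC(C)=O)c(Oc2cc(OC(C)=O)c(Oc3cc(OC(C)=O)c(OCc8ccccc8)c(OC(C)=O)c3Oc4cc(OC(C)=O)c(Oc5cc(OC(C)=O)cc(OC(C)=O)c5Oc6cc(OC(C)=O)c(Oc7cc(OCc8ccccc8)c(OCc8ccccc8)c(OCc8ccccc8)c7)c(OC(C)=O)c6)c(OC(C)=O)c4)c(OC(C)=O)c2)c(OC(C)=O)c1
F4 | step 3 | 2-fluoro-5-(triisopropylsilyloxy)benzaldehyde | O=Cc1cc(O[Si](C(C)C)(C(C)C)C(C)C)ccc1F
F5 | step 3 | 2-[2-fluoro-5-(triisopropylsilyloxy)phenyl]-1,3-dioxolane | Fc1ccc(O[Si](C(C)C)(C(C)C)C(C)C)cc1C1OCCO1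
F6 | step 3 | 3-(1,3-dioxolan-2-yl)-2-fluoro-5-(triisopropylsilyloxy)benzaldehyde | O=Cc1cc(O[Si](C(C)C)(C(C)C)C(C)C)cc(C2OCCO2)c1F
F7 | step 4 | 2-fluoro-5-hydroxyisophthalaldehyde | O=Cc1cc(O)cc(C=O)c1F
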